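The 14-membered carbocycle is cut at C5–C6. In the target the C7 carbinol, flanked by the C8=C19 exo-methylene, lies two methylenes (C6, C5) from C4(C18), whose neighbour C3 carries the lactone oxygen. At the ketone/olefin level this is the γ,δ-unsaturated ketone C7(=O)–C6–C5–C4=C3. One Claisen [3,3] shift therefore turns a 12-membered cyclic enol ether (C3–O–C7, C6 methylene and C8=C19 on C7, 2-propenyl on C3), made by methylenating an α-methylene macrolactone, into the 14-membered ring. It creates C5–C6, the E-C3=C4 olefin and the C7 enone together. Late twofold epoxidation and carboxylate opening then build the oxirane and the δ-lactone.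

Key step: step 12

Remark: atoms carry cembrane numbers (C1–C20) throughout. Where no descriptor is given (C3 before step 12, C15 before step 19, the lactol carbon of 12, the carbinol and oxirane carbon of 2 and 3) the compound is assumed to be carried as a mixture at that centre.

Step 1
Reactants: 1 (E)-geranylacetone
Product: 3 (5E)-9,10-epoxy-6,10-dimethylundec-5-en-2-one (racemic), via bromohydrin 2 (not isolated)
Conditions: NBS, THF/H2O, 0 °C; then K2CO3, MeOH, rt
Reagents that add atoms: water, O
Why: Bromohydrin formation in aqueous THF should favour the terminal trisubstituted olefin of the coiled chain, and base then closes the bromohydrin to the oxirane by intramolecular Williamson substitution, the racemic centre being lost in step 2.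

Step 2
Reactants: 3 (5E)-9,10-epoxy-6,10-dimethylundec-5-en-2-one
Product: 4 (4E)-4-methyl-8-oxonon-4-enal
Conditions: H5IO6, THF/H2O, 0 °C → rt
Reagents that add atoms: none
Why: Periodic acid hydrolyses the oxirane to the glycol and cleaves it (Malaprade glycol cleavage), releasing acetone and leaving the C1 aldehyde, while the methyl ketone and the E olefin are untouched.

Step 3
Reactants: 4 (4E)-4-methyl-8-oxonon-4-enal; 5 ethyl (triphenylphosphoranylidene)acetate
Product: 6 ethyl (2E,6E)-6-methyl-10-oxoundeca-2,6-dienoate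
Conditions: CH2Cl2, rt
Reagents that add atoms: none
Why: Wittig olefination with the stabilised ylide should take place only at the aldehyde, the methyl ketone being far less electrophilic, and give the E enoate (C1=C2) that the conjugate addition needs.

Step 4
Reactants: 6 ethyl (2E,6E)-6-methyl-10-oxoundeca-2,6-dienoate; 7 isopropenylboronic acid pinacol ester
Product: 8 ethyl (3R,6E)-6-methyl-10-oxo-3-(prop-1-en-2-yl)undec-6-enoate (1R in cembrane numbering)
Conditions: Rh(acac)(C2H4)2 (3 mol %), (S)-2,2′-bis(diphenylphosphino)-1,1′-binaphthyl ((S)-BINAP), K3PO4, dioxane/H2O (10:1), 60 °C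
Reagents that add atoms: none
Why: In this Hayashi–Miyaura asymmetric conjugate alkenylation the 2-propenyl group passes from boron to rhodium and inserts into the enoate on the face selected by (S)-BINAP, which by the facial preference known for (E)-2-alkenoates should set C1 as R, a cod-free rhodium source avoiding a racemic background reaction.

Step 5
Reactants: 8 ethyl (3R,6E)-6-methyl-10-oxo-3-(prop-1-en-2-yl)undec-6-enoate
Product: 9 ethyl (3R,6E)-6-methyl-3-(prop-1-en-2-yl)-10-(trifluoromethylsulfonyloxy)undeca-6,10-dienoate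
Conditions: KN(SiMe3)2, THF, −78 °C; PhNTf2, −78 → −20 °C
Reagents that add atoms: N-phenylbis(trifluoromethanesulfonimide), O=S(=O)(N(c1ccccc1)S(=O)(=O)C(F)(F)F)C(F)(F)F
Why: Kinetic deprotonation of the methyl ketone on its methyl side (the ester α-protons are several pK units less acidic) followed by O-sulfonylation should give the 2-triflyloxy-1-alkene (kinetic enol triflate formation), which also masks the ketone for the next steps.

Step 6
Reactants: 9 ethyl (3R,6E)-6-methyl-3-(prop-1-en-2-yl)-10-(trifluoromethylsulfonyloxy)undeca-6,10-dienoate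
Product: 11 (4R)-5-methyl-4-[(3E)-3-methyl-7-(trifluoromethylsulfonyloxy)octa-3,7-dien-1-yl]oxan-2-one (δ-lactone between C16–O and C3; C15 epimers), via hydroxy ester 10 (not isolated)
Conditions: 9-borabicyclo[3.3.1]nonane (9-BBN), THF, 0 °C → rt; NaBO3·4H2O, H2O, rt; then pyridinium p-toluenesulfonate (cat.), toluene, 60 °C
Reagents that add atoms: sodium perborate, [Na+].[Na+].O[B-]1(O)OO[B-](O)(O)OO1
Why: Anti-Markovnikov hydroboration with bulky 9-BBN should select the unhindered 2-propenyl group over the trisubstituted olefin and the electron-poor enol triflate, perborate oxidation spares the triflate, and the δ-hydroxy ester is then deliberately closed to the lactone (acid-catalysed lactonisation) so that no open/cyclic mixture is carried on, C15 forming without control and being corrected in step 19.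

Step 7
Reactants: 11 δ-lactone (4R)-5-methyl-4-[(3E)-3-methyl-7-(trifluoromethylsulfonyloxy)octa-3,7-dien-1-yl]oxan-2-one
Product: 12 (4R)-5-methyl-4-[(3E)-3-methyl-7-(trifluoromethylsulfonyloxy)octa-3,7-dien-1-yl]oxan-2-ol (lactol at C3; anomers and C15 epimers)
Conditions: iBu2AlH (1.1 equiv), CH2Cl2, −78 °C; aq. KNaC4H4O6
Reagents that add atoms: none
Why: Half-reduction of a δ-lactone with iBu2AlH stops at the lactol because the tetrahedral aluminium alkoxide does not collapse at low temperature, which is more dependable than stopping an open-chain ester at the aldehyde, and the enol triflate is inert.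

Step 8
Reactants: 12 lactol (4R)-5-methyl-4-[(3E)-3-methyl-7-(trifluoromethylsulfonyloxy)octa-3,7-dien-1-yl]oxan-2-ol; 13 isopropenylmagnesium bromide
Product: 14 (5E,9R)-11-hydroxy-9-(1-hydroxypropan-2-yl)-6,12-dimethyltrideca-1,5,12-trien-2-yl trifluoromethanesulfonate (seco diol; C3 and C15 epimers)
Conditions: THF, −20 → 0 °C; aq. NH4Cl
Reagents that add atoms: none
Why: Grignard addition to the ring-opened hydroxy aldehyde form of the lactol (the first equivalent deprotonates it) installs C4, C5 and C18 as a 2-methylallyl alcohol, C3 forming as both epimers because it is erased in step 12, and the enol triflate does not couple without a transition-metal catalyst.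

Step 9
Reactants: 14 seco diol (5E,9R)-11-hydroxy-9-(1-hydroxypropan-2-yl)-6,12-dimethyltrideca-1,5,12-trien-2-yl trifluoromethanesulfonate
Product: 15 (5E,9R)-9-[1-(tert-butyldimethylsilyloxy)propan-2-yl]-11-hydroxy-6,12-dimethyltrideca-1,5,12-trien-2-yl trifluoromethanesulfonate (seco hydroxy enol triflate, free C3–OH)
Conditions: TBSCl, imidazole, CH2Cl2, 0 °C
Reagents that add atoms: tert-butyldimethylsilyl chloride, CC(C)(C)[Si](C)(C)Cl
Why: Silyl ether formation with TBSCl and imidazole is selective for the primary C16 hydroxyl over the hindered secondary allylic C3 hydroxyl, which must stay free for the ring closure.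

Step 10
Reactants: 15 seco hydroxy enol triflate (C16–OTBS, free C3–OH)
Product: 16 (6E,10R)-10-[1-(tert-butyldimethylsilyloxy)propan-2-yl]-7-methyl-3-methylidene-12-(prop-1-en-2-yl)oxacyclododec-6-en-2-one (12-membered α-methylene lactone, C7 from CO)
Conditions: Pd(PPh3)4 (10 mol %), CO (1 atm), iPr2NEt, THF, 65 °C, syringe-pump addition (final 2 mM)
Reagents that add atoms: carbon monoxide, [C-]#[O+]
Why: In this palladium-catalysed carbonylative macrolactonisation zerovalent palladium inserts into the C8–OTf bond, CO insertion gives the acylpalladium species (C7) and the C3 hydroxyl captures it under high dilution, closing the 12-membered ring through the C7–O bond at a ring size that allows the strain-free s-trans ester.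

Step 11
Reactants: 16 12-membered α-methylene lactone
Product: 17 (6E,10R)-10-[1-(tert-butyldimethylsilyloxy)propan-2-yl]-7-methyl-2,3-dimethylidene-12-(prop-1-en-2-yl)oxacyclododec-6-ene (cyclic 2-alkoxydiene, C6 from titanium)
Conditions: Cp2Ti(μ-Cl)(μ-CH2)AlMe2 (Tebbe reagent), pyridine, THF/toluene, −40 → 0 °C; aq. NaOH; filtration through basic Al2O3 (pentane, 1 % Et3N)
Reagents that add atoms: Tebbe reagent, C[Al-]1(C)C[Ti](C2C=CC=C2)(C2C=CC=C2)[Cl+]1
Why: Tebbe methylenation of the lactone carbonyl (titanium methylidene [2+2] addition and cycloreversion, driven by the Ti=O bond) turns C7=O into C7=C6H2 at a temperature where the allyl vinyl ether does not yet rearrange, so that no titanium reagent is left to methylenate the ketone of step 12, while exchange with the 1,1-disubstituted olefins is degenerate and pyridine with basic work-up protects the acid-labile alkoxydiene.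

Step 12
Reactants: 17 cyclic 2-alkoxydiene (C3 and C15 epimers)
Product: 18 (1R,3E,11E)-1-[1-(tert-butyldimethylsilyloxy)propan-2-yl]-4,12-dimethyl-8-methylidenecyclotetradeca-3,11-dien-7-one (cembrane numbering)
Conditions: toluene (5 mM), Et3N (trace), 110 °C, degassed, base-washed glass
Reagents that add atoms: none
Why: On heating, the allyl vinyl ether C6=C7–O–C3–C4=C5 of 17 should undergo a concerted suprafacial [3,3] sigmatropic shift through a six-membered chair array, in which the C5–C6 bond forms as the C3–O bond breaks and the ring oxygen becomes the C7 carbonyl, the conjugated enone providing the driving force. The closest known reaction types are the Claisen ring enlargement of lactone-derived 2-methylene cyclic ethers that bear an alkenyl group on the carbinol carbon and the Claisen rearrangement of open-chain allyl vinyl ethers made by ester methylenation, and this 12-membered case lies between them. The 14-membered carbocycle is closed by a two-atom ring enlargement and not by end-to-end cyclisation, since C3 and C7 are already tied by the nine-carbon chain from C2 through C1 and C14 to C8 and the new C5–C6 bond, formed outside the old ring, draws C4, C5 and C6 into it. No stereocentre is created and C3 is erased, so the C3 and C15 epimers need no separation and C1 is a spectator. The step needs E geometry at C3=C4, and the chair provides it by placing the ring carbon C2 equatorial on C3, which avoids a 1,3-diaxial clash with C8 on C7 and matches the extended lactone-like s-trans array C8–C7–O–C3–C2 that the long tether spans without strain, so both C3 epimers should converge on the same E olefin. Dilution, exclusion of acid and the absence of titanium reagent protect the alkoxydiene and the product enone.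

Step 13
Reactants: 18 14-membered dienyl α-methylene ketone
Product: 19 (1R,3E,7S,11E)-1-[1-(tert-butyldimethylsilyloxy)propan-2-yl]-4,12-dimethyl-8-methylidenecyclotetradeca-3,11-dien-7-ol
Conditions: (R)-tetrahydro-1-methyl-3,3-diphenyl-1H,3H-pyrrolo[1,2-c][1,3,2]oxazaborole ((R)-Me-CBS, 0.5 equiv), catecholborane, toluene, −78 °C
Reagents that add atoms: none
Why: In this Corey–Bakshi–Shibata reduction the (R)-oxazaborolidine binds the ketone with the α-branched alkenyl carbon C8 as the large group and C6 as the small one and delivers hydride to the face that gives the 7S allylic alcohol, the low temperature suppressing conjugate reduction.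

Step 14
Reactants: 19 (7S)-allylic alcohol
Product: 20 (1R,3E,7S,11E)-1-[1-(tert-butyldimethylsilyloxy)propan-2-yl]-4,12-dimethyl-8-methylidene-7-(triisopropylsilyloxy)cyclotetradeca-3,11-diene
Conditions: TIPSOTf, 2,6-lutidine, CH2Cl2, −78 → 0 °C
Reagents that add atoms: triisopropylsilyl trifluoromethanesulfonate, CC(C)[Si](OS(=O)(=O)C(F)(F)F)(C(C)C)C(C)C
Why: Silylation with the silyl triflate covers the hindered secondary allylic alcohol as a TIPS ether that is orthogonal to the primary TBS ether, shields the neighbouring C8=C19 olefin and survives the later oxidations.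

Step 15
Reactants: 20 bis-silyl ether (C16–OTBS, C7–OTIPS)
Product: 21 (7S)-7-(triisopropylsilyloxy)cembra-3E,8(19),11E-trien-16-ol (C15 epimers)
Conditions: camphorsulfonic acid (cat.), MeOH/CH2Cl2 (1:1), 0 °C
Reagents that add atoms: none
Why: Acid-catalysed methanolysis removes the unhindered primary TBS ether much faster than the secondary TIPS ether (selective desilylation), freeing C16–OH while no acid-sensitive group is yet present.

Step 16
Reactants: 21 (7S)-7-(triisopropylsilyloxy)cembra-3E,8(19),11E-trien-16-ol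
Product: 22 (7S)-7-(triisopropylsilyloxy)cembra-3E,8(19),11E-trien-16-al (C15 epimers)
Conditions: Dess–Martin periodinane, NaHCO3, CH2Cl2, 0 °C → rt
Reagents that add atoms: none
Why: Dess–Martin oxidation takes the primary alcohol to the aldehyde under buffered neutral conditions that leave the three olefins and the silyl ether untouched.

Step 17
Reactants: 22 (7S)-7-(triisopropylsilyloxy)cembra-3E,8(19),11E-trien-16-al
Product: 23 (7S)-7-(triisopropylsilyloxy)cembra-3E,8(19),11E-trien-16-oic acid (C15 epimers)
Conditions: NaClO2, NaH2PO4, 2-methyl-2-butene, t-BuOH/H2O, 0 °C → rt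
Reagents that add atoms: sodium chlorite, [Na+].[O-]Cl=O
Why: Pinnick oxidation converts the aldehyde into the C16 carboxylic acid, with 2-methyl-2-butene scavenging hypochlorous acid so that the olefins are not chlorinated.

Step 18
Reactants: 23 (7S)-7-(triisopropylsilyloxy)cembra-3E,8(19),11E-trien-16-oic acid
Product: 25 (1R,3R,4S,7S,11S,12S)-11,12-epoxy-4-hydroxy-7-(triisopropylsilyloxy)cembr-8(19)-en-16,3-olide (C15 epimers), via bis-epoxy acid 24 (not isolated)
Conditions: 1,2:4,5-di-O-isopropylidene-β-L-erythro-2,3-hexodiulo-2,6-pyranose (ent-Shi ketone, from L-sorbose, 0.6 equiv), Oxone (2KHSO5·KHSO4·K2SO4), K2CO3, Bu4NHSO4 (cat.), Na2B4O7/Na2EDTA buffer (pH 10.5), MeCN/CH2(OMe)2/H2O, −5 → 0 °C; then citric acid to pH 4–5, EtOAc; pyridinium p-toluenesulfonate (cat.), CH2Cl2, 0 °C → rt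
Reagents that add atoms: potassium peroxymonosulfate (active part of Oxone), [K+].[O-]S(=O)(=O)OO
Why: In this Shi epoxidation the dioxirane of the L-series ketone should attack both E-trisubstituted olefins, which share the same local substitution pattern, through the spiro transition state to give the (3S,4S)- and (11S,12S)-oxiranes (the D-fructose ketone gives the R,R series) faster than the deactivated and shielded C8=C19 olefin, and the C16 carboxyl then opens the 3,4-oxirane at the secondary carbon C3 in a 6-exo attack with inversion (3R) while C4 keeps its oxygen (4S) and the 11,12-oxirane, out of reach of the carboxyl, survives.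

Step 19
Reactants: 25 epoxy hydroxy δ-lactone (C15 epimers)
Product: 26 (1R,3R,4S,7S,11S,12S,15S)-11,12-epoxy-4-hydroxy-7-(triisopropylsilyloxy)cembr-8(19)-en-16,3-olide
Conditions: DBU, toluene, 40 °C
Reagents that add atoms: none
Why: Base-mediated epimerisation through the lactone enolate should drive C15 to the thermodynamically preferred 15S epimer, in which the C17 methyl is trans to C14 and all three substituents of the δ-lactone are equatorial.

Step 20
Reactants: 26 (15S)-configured TIPS ether
Product: 27 CNP0262409.2, (1R,3R,4S,7S,11S,12S,15S)-11,12-epoxy-4,7-dihydroxycembr-8(19)-en-16,3-olide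
Conditions: Bu4NF, AcOH, THF, 0 °C → rt
Reagents that add atoms: none
Why: Fluoride cleaves the Si–O bond of the TIPS ether (desilylation), and the acetic acid buffer keeps the lactone, the oxirane and the C15 configuration set in step 19 intact.

Compound list
1 | (E)-geranylacetone, (5E)-6,10-dimethylundeca-5,9-dien-2-one | CC(=O)CC/C=C(\C)CCC=C(C)C | starting material
2 | (5E)-9-bromo-10-hydroxy-6,10-dimethylundec-5-en-2-one (racemic) | CC(=O)CC/C=C(\C)CCC(Br)C(C)(C)O | intermediate
3 | (5E)-9,10-epoxy-6,10-dimethylundec-5-en-2-one (racemic) | CC(=O)CC/C=C(\C)CCC1OC1(C)C | intermediate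
4 | (4E)-4-methyl-8-oxonon-4-enal | CC(=O)CC/C=C(\C)CCC=O | intermediate
5 | ethyl (triphenylphosphoranylidene)acetate | CCOC(=O)C=P(c1ccccc1)(c1ccccc1)c1ccccc1 | starting material
6 | ethyl (2E,6E)-6-methyl-10-oxoundeca-2,6-dienoate | CC(=O)CC/C=C(\C)CC/C=C/C(=O)OCC | intermediate
7 | isopropenylboronic acid pinacol ester, 4,4,5,5-tetramethyl-2-(prop-1-en-2-yl)-1,3,2-dioxaborolane | CC(=C)B1OC(C)(C)C(C)(C)O1 | starting material
8 | ethyl (3R,6E)-6-methyl-10-oxo-3-(prop-1-en-2-yl)undec-6-enoate | CC(=O)CC/C=C(\C)CC[C@@H](C(C)=C)CC(=O)OCC | intermediate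
9 | ethyl (3R,6E)-6-methyl-3-(prop-1-en-2-yl)-10-(trifluoromethylsulfonyloxy)undeca-6,10-dienoate | C=C(OS(=O)(=O)C(F)(F)F)CC/C=C(\C)CC[C@@H](C(C)=C)CC(=O)OCC | intermediate
10 | ethyl (3R,6E)-3-(1-hydroxypropan-2-yl)-6-methyl-10-(trifluoromethylsulfonyloxy)undeca-6,10-dienoate (C15 epimers) | C=C(OS(=O)(=O)C(F)(F)F)CC/C=C(\C)CC[C@@H](C(C)CO)CC(=O)OCC | intermediate
11 | (4R)-5-methyl-4-[(3E)-3-methyl-7-(trifluoromethylsulfonyloxy)octa-3,7-dien-1-yl]oxan-2-one (C15 epimers) | C=C(OS(=O)(=O)C(F)(F)F)CC/C=C(\C)CC[C@@H]1CC(=O)OCC1C | intermediate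
12 | (4R)-5-methyl-4-[(3E)-3-methyl-7-(trifluoromethylsulfonyloxy)octa-3,7-dien-1-yl]oxan-2-ol (anomers, C15 epimers) | C=C(OS(=O)(=O)C(F)(F)F)CC/C=C(\C)CC[C@@H]1CC(O)OCC1C | intermediate
13 | isopropenylmagnesium bromide | CC(=C)[Mg]Br | starting material
14 | (5E,9R)-11-hydroxy-9-(1-hydroxypropan-2-yl)-6,12-dimethyltrideca-1,5,12-trien-2-yl trifluoromethanesulfonate (C3 and C15 epimers) | C=C(OS(=O)(=O)C(F)(F)F)CC/C=C(\C)CC[C@@H](C(C)CO)CC(O)C(C)=C | intermediate
15 | (5E,9R)-9-[1-(tert-butyldimethylsilyloxy)propan-2-yl]-11-hydroxy-6,12-dimethyltrideca-1,5,12-trien-2-yl trifluoromethanesulfonate (C3 and C15 epimers) | C=C(OS(=O)(=O)C(F)(F)F)CC/C=C(\C)CC[C@@H](C(C)CO[Si](C)(C)C(C)(C)C)CC(O)C(C)=C | intermediate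
16 | (6E,10R)-10-[1-(tert-butyldimethylsilyloxy)propan-2-yl]-7-methyl-3-methylidene-12-(prop-1-en-2-yl)oxacyclododec-6-en-2-one (C3 and C15 epimers) | C=C1CC/C=C(\C)CC[C@@H](C(C)CO[Si](C)(C)C(C)(C)C)CC(C(C)=C)OC1=O | intermediate
17 | (6E,10R)-10-[1-(tert-butyldimethylsilyloxy)propan-2-yl]-7-methyl-2,3-dimethylidene-12-(prop-1-en-2-yl)oxacyclododec-6-ene (C3 and C15 epimers) | C=C1CC/C=C(\C)CC[C@@H](C(C)CO[Si](C)(C)C(C)(C)C)CC(C(C)=C)OC1=C | intermediate
18 | (1R,3E,11E)-1-[1-(tert-butyldimethylsilyloxy)propan-2-yl]-4,12-dimethyl-8-methylidenecyclotetradeca-3,11-dien-7-one (cembrane numbering, C15 epimers) | C=C1CC/C=C(\C)CC[C@@H](C(C)CO[Si](C)(C)C(C)(C)C)C/C=C(\C)CCC1=O | intermediate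
19 | (1R,3E,7S,11E)-1-[1-(tert-butyldimethylsilyloxy)propan-2-yl]-4,12-dimethyl-8-methylidenecyclotetradeca-3,11-dien-7-ol (C15 epimers) | C=C1CC/C=C(\C)CC[C@@H](C(C)CO[Si](C)(C)C(C)(C)C)C/C=C(\C)CC[C@@H]1O | intermediate
20 | (1R,3E,7S,11E)-1-[1-(tert-butyldimethylsilyloxy)propan-2-yl]-4,12-dimethyl-8-methylidene-7-(triisopropylsilyloxy)cyclotetradeca-3,11-diene (C15 epimers) | C=C1CC/C=C(\C)CC[C@@H](C(C)CO[Si](C)(C)C(C)(C)C)C/C=C(\C)CC[C@@H]1O[Si](C(C)C)(C(C)C)C(C)C | intermediate
21 | (1R,7S)-7-(triisopropylsilyloxy)cembra-3E,8(19),11E-trien-16-ol (C15 epimers) | C=C1CC/C=C(\C)CC[C@@H](C(C)CO)C/C=C(\C)CC[C@@H]1O[Si](C(C)C)(C(C)C)C(C)C | intermediate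
22 | (1R,7S)-7-(triisopropylsilyloxy)cembra-3E,8(19),11E-trien-16-al (C15 epimers) | C=C1CC/C=C(\C)CC[C@@H](C(C)C=O)C/C=C(\C)CC[C@@H]1O[Si](C(C)C)(C(C)C)C(C)C | intermediate
23 | (1R,7S)-7-(triisopropylsilyloxy)cembra-3E,8(19),11E-trien-16-oic acid (C15 epimers) | C=C1CC/C=C(\C)CC[C@@H](C(C)C(=O)O)C/C=C(\C)CC[C@@H]1O[Si](C(C)C)(C(C)C)C(C)C | intermediate
24 | (1R,3S,4S,7S,11S,12S)-3,4:11,12-diepoxy-7-(triisopropylsilyloxy)cembr-8(19)-en-16-oic acid (C15 epimers) | C=C1CC[C@@H]2O[C@@]2(C)CC[C@@H](C(C)C(=O)O)C[C@@H]2O[C@@]2(C)CC[C@@H]1O[Si](C(C)C)(C(C)C)C(C)C | intermediate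
25 | (1R,3R,4S,7S,11S,12S)-11,12-epoxy-4-hydroxy-7-(triisopropylsilyloxy)cembr-8(19)-en-16,3-olide (C15 epimers) | C=C1CC[C@@H]2O[C@@]2(C)CC[C@@H]2C[C@@H](OC(=O)C2C)[C@@](C)(O)CC[C@@H]1O[Si](C(C)C)(C(C)C)C(C)C | intermediate
26 | (1R,3R,4S,7S,11S,12S,15S)-11,12-epoxy-4-hydroxy-7-(triisopropylsilyloxy)cembr-8(19)-en-16,3-olide | C=C1CC[C@@H]2O[C@@]2(C)CC[C@@H]2C[C@@H](OC(=O)[C@H]2C)[C@@](C)(O)CC[C@@H]1O[Si](C(C)C)(C(C)C)C(C)C | intermediate
27 | CNP0262409.2, (1R,3R,4S,7S,11S,12S,15S)-11,12-epoxy-4,7-dihydroxycembr-8(19)-en-16,3-olide | C=C1CC[C@@H]2O[C@@]2(C)CC[C@@H]2C[C@@H](OC(=O)[C@H]2C)[C@@](C)(O)CC[C@@H]1O | target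

Total step count: 20. Longest linear sequence: 20 steps, from (E)-geranylacetone 1 to 27; the route is fully linear.

Steps most likely to fail

Step 12, together with the methylenation of step 11 that feeds it. The acid-labile alkoxydiene may hydrolyse back to the lactone or oligomerise, and the [3,3] shift in the 12-membered ring may be slower than these losses. The fallback sets out from 15 and comes back at 18. A Johnson–Claisen rearrangement of the C3 alcohol (MeC(OEt)3, catalytic propionic acid, 140 °C) makes the same C5–C6 bond and E-C3=C4 olefin in the open chain and gives the γ,δ-unsaturated ethyl ester F1. Reduction with iBu2AlH at −78 °C gives the seco aldehyde F2. A Nozaki–Hiyama–Kishi ring closure (CrCl2, catalytic NiCl2, DMSO/THF, high dilution) then joins C7 of the aldehyde to C8 of the enol triflate and gives the macrocyclic allylic alcohol F3 as C7 epimers. Dess–Martin oxidation of this alcohol returns the enone 18.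

Step 10. Intermolecular esterification may outrun ring closure, and zerovalent palladium may ionise the allylic ester as it forms. The fallback sets out from 15 and comes back at 16. The triflate is carbonylated intermolecularly (Pd(OAc)2, PPh3, CO, MeOH, Et3N, DMF) to the methyl 2-methylene ester F4. LiOH in THF/H2O gives the seco hydroxy acid F5. A Shiina macrolactonisation (2-methyl-6-nitrobenzoic anhydride, DMAP, toluene, slow addition) then closes the same C7–O bond without palladium and gives 16.

Step 18. The dioxirane may also attack the C8=C19 methylene, the ring conformation may override the catalyst at one of the two olefins, and acid may open an oxirane at its tertiary carbon. The fallback sets out from 18 and comes back at 27. It keeps C7 as the ketone, so that C8=C19 is a conjugated, electron-poor olefin during the dioxirane step. HF·pyridine in THF removes the TBS group to give the hydroxy enone F6. Dess–Martin and Pinnick oxidations give the keto aldehyde F7 and the keto acid F8. The Shi epoxidation of step 18 gives the bis-epoxy keto acid F9, which lactonises on the same acidic work-up to the keto hydroxy lactone F10. The oxazaborolidine reduction of step 13 then sets C7 and gives the (7S)-diol lactone F11 as a C15 mixture. The DBU equilibration of step 19 gives 27 directly. This order is shorter but exposes the reactive enone to aqueous base and allows a C4–OH/C7 hemiketal, which is why it is held in reserve.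

Further compounds
F1 | step 12 | ethyl (4E,7R,10E)-7-[1-(tert-butyldimethylsilyloxy)propan-2-yl]-4,10-dimethyl-14-(trifluoromethylsulfonyloxy)pentadeca-4,10,14-trienoate (C15 epimers) | C=C(OS(=O)(=O)C(F)(F)F)CC/C=C(\C)CC[C@@H](C(C)CO[Si](C)(C)C(C)(C)C)C/C=C(\C)CCC(=O)OCC
F2 | step 12 | (4E,7R,10E)-7-[1-(tert-butyldimethylsilyloxy)propan-2-yl]-4,10-dimethyl-14-(trifluoromethylsulfonyloxy)pentadeca-4,10,14-trienal (C15 epimers) | C=C(OS(=O)(=O)C(F)(F)F)CC/C=C(\C)CC[C@@H](C(C)CO[Si](C)(C)C(C)(C)C)C/C=C(\C)CCC=O
F3 | step 12 | (1R,3E,11E)-1-[1-(tert-butyldimethylsilyloxy)propan-2-yl]-4,12-dimethyl-8-methylidenecyclotetradeca-3,11-dien-7-ol (C7 and C15 epimers) | C=C1CC/C=C(\C)CC[C@@H](C(C)CO[Si](C)(C)C(C)(C)C)C/C=C(\C)CCC1O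
F4 | step 10 | methyl (5E,9R)-9-[1-(tert-butyldimethylsilyloxy)propan-2-yl]-11-hydroxy-6,12-dimethyl-2-methylidenetrideca-5,12-dienoate (C3 and C15 epimers) | COC(=O)C(=C)CC/C=C(\C)CC[C@@H](C(C)CO[Si](C)(C)C(C)(C)C)CC(O)C(C)=C
F5 | step 10 | (5E,9R)-9-[1-(tert-butyldimethylsilyloxy)propan-2-yl]-11-hydroxy-6,12-dimethyl-2-methylidenetrideca-5,12-dienoic acid (C3 and C15 epimers) | OC(=O)C(=C)CC/C=C(\C)CC[C@@H](C(C)CO[Si](C)(C)C(C)(C)C)CC(O)C(C)=C
F6 | step 18 | (1R,3E,11E)-1-(1-hydroxypropan-2-yl)-4,12-dimethyl-8-methylidenecyclotetradeca-3,11-dien-7-one (C15 epimers) | C=C1CC/C=C(\C)CC[C@@H](C(C)CO)C/C=C(\C)CCC1=O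
F7 | step 18 | (1R)-7-oxocembra-3E,8(19),11E-trien-16-al (C15 epimers) | C=C1CC/C=C(\C)CC[C@@H](C(C)C=O)C/C=C(\C)CCC1=O
F8 | step 18 | (1R)-7-oxocembra-3E,8(19),11E-trien-16-oic acid (C15 epimers) | C=C1CC/C=C(\C)CC[C@@H](C(C)C(=O)O)C/C=C(\C)CCC1=O
F9 | step 18 | (1R,3S,4S,11S,12S)-3,4:11,12-diepoxy-7-oxocembr-8(19)-en-16-oic acid (C15 epimers) | C=C1CC[C@@H]2O[C@@]2(C)CC[C@@H](C(C)C(=O)O)C[C@@H]2O[C@@]2(C)CCC1=O
F10 | step 18 | (1R,3R,4S,11S,12S)-11,12-epoxy-4-hydroxy-7-oxocembr-8(19)-en-16,3-olide (C15 epimers) | C=C1CC[C@@H]2O[C@@]2(C)CC[C@@H]2C[C@@H](OC(=O)C2C)[C@@](C)(O)CCC1=O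
F11 | step 18 | (1R,3R,4S,7S,11S,12S)-11,12-epoxy-4,7-dihydroxycembr-8(19)-en-16,3-olide (C15 epimers) | C=C1CC[C@@H]2O[C@@]2(C)CC[C@@H]2C[C@@H](OC(=O)C2C)[C@@](C)(O)CC[C@@H]1O
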